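## Retrosynthetic overview

- **Final disconnection:** the C3′–C4′ single bond (a CH2 joined to the methyl-bearing alkene carbon of the undecadienylidene chain) and the C4′–CH3 bond. In the forward direction a C11 dienyl lactone and a C13 1,1-dichloroalkene are joined in one flask by hydroboration, trans-selective B-alkyl Suzuki–Miyaura coupling and Negishi methylation.
- **Enabling feature:** C4′ is an sp2 carbon with two carbon substituents, C3′H2 trans and CH3 cis to the C6′ chain, so it can start as a CCl2 terminus whose two C–Cl bonds differ sterically. C2′–C3′ sits next to the exocyclic C3=C1′ bond, which is conjugated with C2=O of the γ-butyrolactone ring, so it can start as a vinyl group whose inner neighbour is inert to boranes.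
- **Dichloroalkene half:** geranyl acetate supplies the C8′=C9′ E-alkene. It is taken through ozonolysis, CCl2 olefination (CCl4 becomes C4′), enal formation, methylenation, and a second diene hydroboration/Suzuki coupling with 4-bromofuran-2(5H)-one.
- **Dienyl lactone half:** (S)-5-(hydroxymethyl)butyrolactone supplies C5. It is taken through oxidation, isopropylidene Wittig, acrolein aldol, and acetylation/E1cB.
- **Rings:** none is closed in the route. The butenolide ring enters intact in step 6, the γ-butyrolactone ring enters in step 7, and the two meet in step 11.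

Key step: step 11

Remark: the carbinol carbon C5 of the γ-lactone reads as S in the target. This is the same descriptor and spatial arrangement as in commercial (S)-5-(hydroxymethyl)butyrolactone, so no inversion is needed. Commercial geranyl acetate is taken as the pure 2E isomer.

## Route

Step 1
Reactants: 1 geranyl acetate [(2E)-3,7-dimethylocta-2,6-dien-1-yl acetate]
Product: 3 (2E)-3-methyl-6-oxohex-2-en-1-yl acetate, via secondary ozonide 2 (not isolated)
Conditions: O3 (1 equiv, dye end point), CH2Cl2, −78 °C; PPh3, −78 °C to rt
Reagents that add atoms: ozone, [O-][O+]=O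
Why: Chemoselective ozonolysis with reductive work-up: electrophilic ozone attacks the electron-rich C6=C7 alkene much faster than the C2=C3 alkene, which is deactivated by the allylic acetoxy group, so the E-alkene is kept and PPh3 reduces ozonide 2 to the aldehyde.

Step 2
Reactants: 3 (2E)-3-methyl-6-oxohex-2-en-1-yl acetate
Product: 4 (2E)-7,7-dichloro-3-methylhepta-2,6-dien-1-yl acetate
Conditions: PPh3, CCl4, THF, 60 °C
Reagents that add atoms: carbon tetrachloride, ClC(Cl)(Cl)Cl
Why: Wittig-type dichloromethylenation: Ph3P=CCl2 formed in situ from PPh3 and CCl4 converts the aldehyde into the 1,1-dichloroalkene under neutral conditions that leave the allylic acetate and the E-alkene alone.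

Step 3
Reactants: 4 (2E)-7,7-dichloro-3-methylhepta-2,6-dien-1-yl acetate
Product: 5 (2E)-7,7-dichloro-3-methylhepta-2,6-dien-1-ol
Conditions: K2CO3 (cat.), MeOH, 0 °C to rt
Reagents that add atoms: none
Why: Base-catalysed transesterification with methanol removes the acetate, and neither the dichloroalkene nor the trisubstituted alkene reacts with carbonate.

Step 4
Reactants: 5 (2E)-7,7-dichloro-3-methylhepta-2,6-dien-1-ol
Product: 6 (2E)-7,7-dichloro-3-methylhepta-2,6-dienal
Conditions: activated MnO2, CH2Cl2, rt
Reagents that add atoms: none
Why: Selective allylic alcohol oxidation on activated MnO2 stops at the enal and keeps the E geometry.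

Step 5
Reactants: 6 (2E)-7,7-dichloro-3-methylhepta-2,6-dienal
Product: 7 (5E)-1,1-dichloro-5-methylocta-1,5,7-triene
Conditions: Ph3PCH3Br, n-BuLi, THF, 0 °C; 6, −78 °C to rt
Reagents that add atoms: methyltriphenylphosphonium bromide, C[P+](c1ccccc1)(c1ccccc1)c1ccccc1.[Br-]
Why: Wittig methylenation of the enal gives the terminal 1,3-diene with the E-trisubstituted alkene retained, and the ylide does not touch the dichloroalkene.

Step 6
Reactants: 7 (5E)-1,1-dichloro-5-methylocta-1,5,7-triene; 8 4-bromofuran-2(5H)-one
Product: 10 4-[(3E)-8,8-dichloro-4-methylocta-3,7-dien-1-yl]furan-2(5H)-one, via B-alkyl-9-BBN 9 (not isolated)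
Conditions: (i) 9-BBN-H, THF, 0 °C to rt; (ii) 8, PdCl2(dppf) (cat.), AsPh3 (cat.), K3PO4 (aq.), DMF–THF, rt
Reagents that add atoms: 9-BBN-H, B1C2CCCC1CCC2 (boron and its ring only in 9; one H stays in 10)
Why: Hydroboration/B-alkyl Suzuki–Miyaura coupling: 9-BBN-H adds only to the monosubstituted terminus of the 1,3-diene with boron on the end carbon, and Pd(dppf) at room temperature inserts into the activated vinylogous acyl C–Br bond of 8 but not into the C–Cl bonds.

Step 7
Reactants: 11 (5S)-5-(hydroxymethyl)dihydrofuran-2(3H)-one
Product: 12 (2S)-5-oxotetrahydrofuran-2-carbaldehyde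
Conditions: Dess–Martin periodinane, CH2Cl2, 0 °C to rt; filtered, used crude
Reagents that add atoms: none
Why: Dess–Martin oxidation under neutral, water-free conditions should give the sensitive α-oxygenated aldehyde without epimerisation of the stereocentre taken from the chiral pool.

Step 8
Reactants: 12 (2S)-5-oxotetrahydrofuran-2-carbaldehyde
Product: 13 (5S)-5-(2-methylprop-1-en-1-yl)dihydrofuran-2(3H)-one
Conditions: i-PrPPh3I, n-BuLi, THF, 0 °C; 12, −78 °C to 0 °C
Reagents that add atoms: isopropyltriphenylphosphonium iodide, CC(C)[P+](c1ccccc1)(c1ccccc1)c1ccccc1.[I-]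
Why: Wittig olefination with the non-stabilised isopropylidene ylide: at −78 °C the aldehyde is far more electrophilic than the lactone, no alkene geometry arises because the new terminus carries two methyl groups, and C5 keeps its S configuration because none of its bonds is broken.

Step 9
Reactants: 13 (5S)-5-(2-methylprop-1-en-1-yl)dihydrofuran-2(3H)-one; 14 acrolein
Product: 16 (5S)-3-(1-hydroxyprop-2-en-1-yl)-5-(2-methylprop-1-en-1-yl)dihydrofuran-2(3H)-one (mixture of diastereomers at C3 and at the carbinol carbon), via lithium enolate 15 (not isolated)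
Conditions: LDA, THF, −78 °C; 14, −78 °C; AcOH quench
Reagents that add atoms: none
Why: Kinetic lithium enolate aldol addition, which goes 1,2 to acrolein at −78 °C; the two new stereocentres need no control because both are erased in step 10.

Step 10
Reactants: 16 (5S)-3-(1-hydroxyprop-2-en-1-yl)-5-(2-methylprop-1-en-1-yl)dihydrofuran-2(3H)-one
Product: 18 (3E,5S)-5-(2-methylprop-1-en-1-yl)-3-(prop-2-en-1-ylidene)dihydrofuran-2(3H)-one, via allylic acetate 17 (not isolated)
Conditions: Ac2O, Et3N, DMAP (cat.), CH2Cl2, 0 °C to rt; DBU, rt
Reagents that add atoms: acetic anhydride, CC(=O)OC(C)=O (acetyl group only in 17)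
Why: Acetylation followed by E1cB elimination: DBU removes the acidic C3–H, acetate leaves from the enolate, and the conformer that turns the vinyl group away from the carbonyl oxygen should give mainly the E-alkylidene lactone, from which any Z isomer is removed by chromatography.

Step 11
Reactants: 18 (3E,5S)-5-(2-methylprop-1-en-1-yl)-3-(prop-2-en-1-ylidene)dihydrofuran-2(3H)-one; 10 4-[(3E)-8,8-dichloro-4-methylocta-3,7-dien-1-yl]furan-2(5H)-one
Product: 21 (3E,5S)-3-[(4E,8E)-4,8-dimethyl-11-(5-oxo-2,5-dihydrofuran-3-yl)undeca-4,8-dien-1-ylidene]-5-(2-methylprop-1-en-1-yl)dihydrofuran-2(3H)-one, via B-alkyl-9-BBN 19 (not isolated), via Z-chloroalkene 20 (not isolated)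
Conditions: (i) 18 (slight excess), 9-BBN-H, THF, 0 °C to rt; (ii) 10, Pd2(dba)3 (cat.), XantPhos (cat.), K3PO4, THF, 65 °C; (iii) MeZnCl, Pd(P-t-Bu3)2 (cat.), same flask, rt to 50 °C
Reagents that add atoms: methylzinc chloride, C[Zn]Cl (CH3 of 21); 9-BBN-H, B1C2CCCC1CCC2 (boron and its ring only in 19; one H stays in 21)
Why: 9-BBN-H adds across the only monosubstituted C=C of 18 with boron on the terminal carbon (the exocyclic C=C is trisubstituted and drained by the lactone C=O, the isobutenyl C=C is trisubstituted and shielded by the ring carbon next to it), which gives homoallylic borane 19 as in the known selective hydroboration of terminal 1,3-dienes. Pd(0) carrying the wide-bite-angle bisphosphine then inserts into the C–Cl bond of 10 that lies trans to the alkyl chain, the phosphate-activated borane transmetalates, and reductive elimination forms the CH2–C(sp2) bond with retention, which is the known trans-selective B-alkyl Suzuki–Miyaura monocoupling of 1,1-dichloro-1-alkenes. The coupling should stop at Z-chloroalkene 20 because the remaining C–Cl bond has lost the activating geminal chlorine and is shielded by the cis chain, so it needs the electron-rich Pd(P-t-Bu3)2, which with MeZnCl replaces it with retention (Negishi coupling of alkenyl chlorides). No ring is closed and no stereocentre is made; the only new stereo-element is the E-alkene, and it is controlled by the steric difference between the two chlorine atoms and by the retentive course of both couplings. The step needs chemoselectivity against two lactones, three further alkenes and the allylic C5–O bond: borane, phosphate and organozinc do not attack lactones at these temperatures, fast reductive elimination from the chelated palladium should outrun β-hydride loss from the homoallylic ligand, and the allylic C–O bond is flanked by a trisubstituted alkene that binds Pd(0) poorly. In one flask the operation joins the C11 and C13 halves, turns the vinyl group into the C2′–C3′ spacer, sets the central E-alkene and installs its methyl group.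

## Compound list

1 | geranyl acetate | CC(C)=CCC/C(C)=C/COC(C)=O | starting material
2 | secondary ozonide of the C6=C7 alkene of 1 | CC1(C)OOC(CC/C(C)=C/COC(C)=O)O1 | intermediate
3 | (2E)-3-methyl-6-oxohex-2-en-1-yl acetate | O=CCC/C(C)=C/COC(C)=O | intermediate
4 | (2E)-7,7-dichloro-3-methylhepta-2,6-dien-1-yl acetate | ClC(Cl)=CCC/C(C)=C/COC(C)=O | intermediate
5 | (2E)-7,7-dichloro-3-methylhepta-2,6-dien-1-ol | ClC(Cl)=CCC/C(C)=C/CO | intermediate
6 | (2E)-7,7-dichloro-3-methylhepta-2,6-dienal | ClC(Cl)=CCC/C(C)=C/C=O | intermediate
7 | (5E)-1,1-dichloro-5-methylocta-1,5,7-triene | ClC(Cl)=CCC/C(C)=C/C=C | intermediate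
8 | 4-bromofuran-2(5H)-one | BrC1=CC(=O)OC1 | starting material
9 | 9-[(3E)-8,8-dichloro-4-methylocta-3,7-dien-1-yl]-9-borabicyclo[3.3.1]nonane | ClC(Cl)=CCC/C(C)=C/CCB1C2CCCC1CCC2 | intermediate
10 | 4-[(3E)-8,8-dichloro-4-methylocta-3,7-dien-1-yl]furan-2(5H)-one | ClC(Cl)=CCC/C(C)=C/CCC1=CC(=O)OC1 | intermediate
11 | (5S)-5-(hydroxymethyl)dihydrofuran-2(3H)-one | OC[C@@H]1CCC(=O)O1 | starting material
12 | (2S)-5-oxotetrahydrofuran-2-carbaldehyde | O=C[C@@H]1CCC(=O)O1 | intermediate
13 | (5S)-5-(2-methylprop-1-en-1-yl)dihydrofuran-2(3H)-one | CC(C)=C[C@@H]1CCC(=O)O1 | intermediate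
14 | acrolein | C=CC=O | starting material
15 | lithium enolate of 13 | CC(C)=C[C@@H]1CC=C([O-])O1.[Li+] | intermediate
16 | (5S)-3-(1-hydroxyprop-2-en-1-yl)-5-(2-methylprop-1-en-1-yl)dihydrofuran-2(3H)-one, diastereomer mixture | CC(C)=C[C@@H]1CC(C(O)C=C)C(=O)O1 | intermediate
17 | acetate of 16, diastereomer mixture | CC(C)=C[C@@H]1CC(C(OC(C)=O)C=C)C(=O)O1 | intermediate
18 | (3E,5S)-5-(2-methylprop-1-en-1-yl)-3-(prop-2-en-1-ylidene)dihydrofuran-2(3H)-one | CC(C)=C[C@@H]1C/C(=C\C=C)C(=O)O1 | intermediate
19 | (3E,5S)-3-[3-(9-borabicyclo[3.3.1]nonan-9-yl)propylidene]-5-(2-methylprop-1-en-1-yl)dihydrofuran-2(3H)-one | CC(C)=C[C@@H]1C/C(=C\CCB2C3CCCC2CCC3)C(=O)O1 | intermediate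
20 | (3E,5S)-3-[(4Z,8E)-4-chloro-8-methyl-11-(5-oxo-2,5-dihydrofuran-3-yl)undeca-4,8-dien-1-ylidene]-5-(2-methylprop-1-en-1-yl)dihydrofuran-2(3H)-one | CC(C)=C[C@@H]1C/C(=C\CC/C(Cl)=C/CC/C(C)=C/CCC2=CC(=O)OC2)C(=O)O1 | intermediate
21 | (3E,5S)-3-[(4E,8E)-4,8-dimethyl-11-(5-oxo-2,5-dihydrofuran-3-yl)undeca-4,8-dien-1-ylidene]-5-(2-methylprop-1-en-1-yl)dihydrofuran-2(3H)-one (CNP0237694.1) | CC(C)=C[C@@H]1C/C(=C\CC/C(C)=C/CC/C(C)=C/CCC2=CC(=O)OC2)C(=O)O1 | target

## Step count and risks

Total steps: 11. Longest linear sequence: 7 (steps 1–6 and 11).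

Steps most likely to fail:

**1. Step 11.** The hydroboration of the electron-poor diene may be slow. The borane could then begin to attack the isobutenyl alkene or deliver hydride in a conjugate sense to the dienyl lactone, and the coupling would be starved of its alkyl partner.

The fallback sets out from 17, which is isolated after the acetylation half of step 10 instead of being eliminated, and comes back to the route at 20. The vinyl group of 17 is an isolated monosubstituted alkene and should take up 9-BBN-H normally to give the γ-acetoxy borane F1. The same Pd/XantPhos coupling with 10 gives the β-acetoxy lactone F2. DBU (or already the phosphate) then expels acetate by E1cB to give 20, which is isolated and methylated as in the last stage of step 11. The alkylidene is thus created after the union rather than before it.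

**2. Step 6.** The aqueous base may hydrolyse the vinylogous acyl bromide faster than the borane transmetalates, and the borane would then be lost by protodeboronation.

The fallback sets out from 5 and comes back at 10. It builds the butenolide by dearomatising oxidation of a furan instead of by cross-coupling.
- An Appel reaction (CBr4, PPh3) gives the allylic bromide F3.
- Coupling of F3 with (furan-3-ylmethyl)magnesium chloride F4 (from 3-(chloromethyl)furan and Mg) under Li2CuCl4 catalysis gives the 3-alkylfuran F5.
- Singlet oxygen (O2, rose bengal, light) with i-Pr2NEt at −78 °C turns the furan, which reacts faster than the alkenes, regioselectively into the γ-hydroxybutenolide F6.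
- NaBH4 followed by acid closes F6 to 10.

**3. Step 8.** The hindered, strongly basic isopropylidene ylide may add slowly, so enolisation of the α-oxygenated aldehyde (erosion of the C5 configuration) and opening of the lactone could compete.

The fallback sets out from 12 and comes back at 13. The small, fast methylene ylide (Ph3P=CH2, −78 °C) gives (5S)-5-vinyldihydrofuran-2(3H)-one F7. Olefin cross-metathesis of F7 in 2-methylbut-2-ene with a second-generation ruthenium catalyst then installs the two methyl groups under neutral conditions.

## Further compounds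

F1 | step 11 | 9-BBN adduct of acetate 17 (boron on the terminal carbon) | CC(C)=C[C@@H]1CC(C(CCB2C3CCCC2CCC3)OC(C)=O)C(=O)O1
F2 | step 11 | β-acetoxy lactone carrying the coupled Z-chloroalkene chain | CC(C)=C[C@@H]1CC(C(CC/C(Cl)=C/CC/C(C)=C/CCC2=CC(=O)OC2)OC(C)=O)C(=O)O1
F3 | step 6 | (2E)-1-bromo-7,7-dichloro-3-methylhepta-2,6-diene | ClC(Cl)=CCC/C(C)=C/CBr
F4 | step 6 | (furan-3-ylmethyl)magnesium chloride | Cl[Mg]Cc1ccoc1
F5 | step 6 | 3-[(3E)-8,8-dichloro-4-methylocta-3,7-dien-1-yl]furan | ClC(Cl)=CCC/C(C)=C/CCc1ccoc1
F6 | step 6 | 4-[(3E)-8,8-dichloro-4-methylocta-3,7-dien-1-yl]-5-hydroxyfuran-2(5H)-one | ClC(Cl)=CCC/C(C)=C/CCC1=CC(=O)OC1O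
F7 | step 8 | (5S)-5-vinyldihydrofuran-2(3H)-one | C=C[C@@H]1CCC(=O)O1
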